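**Retrosynthetic overview**

1. Ring C (the pyran) is closed last, through the O1–C2 bond, by intramolecular Mitsunobu etherification of phenol-alcohol 13; the prenyl group comes from an aryl bromide by Stille coupling.
2. C2 comes from ozonolysis of a propenyl group. That propenyl group, the C3–C1' bond and the C3 stereocenter are all made in one aromatic Claisen rearrangement of the (R)-aryl allyl ether 8, with 1,3-chirality transfer.
3. Ether 8 comes from cross-metathesis of allylarene 4 with the (R)-butenyl aryl ether 7; 7 is made from (S)-but-3-en-2-ol by Mitsunobu inversion.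
4. Allylarene 4 (the future C4–C4a bond) comes from a first aromatic Claisen rearrangement of the mono-allyl ether of the symmetrical dihydroxybenzaldehyde 1.
5. Rings A and B are bought as arenes; ring C is the only ring formed.

Assumption: 1, 5, 6 and tributyl(3-methylbut-2-en-1-yl)stannane are bought as catalogue compounds.

**Route**

Step 1
Reactants: 1 2,6-dihydroxy-4-methoxybenzaldehyde
Product: 2 2-(allyloxy)-6-hydroxy-4-methoxybenzaldehyde
Conditions: allyl bromide (1.05 equiv), K2CO3 (1.1 equiv), acetone, reflux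
Reagents that add atoms: allyl bromide, C=CCBr
Why: Williamson O-alkylation; the two hydroxyls of 1 are equivalent, and after the first alkylation the remaining one is locked in a hydrogen bond to the aldehyde, so mono-allylation stops cleanly.

Step 2
Reactants: 2 2-(allyloxy)-6-hydroxy-4-methoxybenzaldehyde
Product: 4 3-allyl-2,6-dihydroxy-4-methoxybenzaldehyde, via 5-allyl-6-oxocyclohexadiene tautomer 3 (not isolated)
Conditions: PhNEt2, 190 °C, sealed tube, 4 h
Reagents that add atoms: none
Why: Aromatic Claisen ([3,3]-sigmatropic) rearrangement delivers the allyl group to the only free ortho carbon (the other ortho carbon carries the formyl group), and tautomerisation of dienone 3 restores the phenol; this makes the future C4–C4a bond.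

Step 3
Reactants: 5 2-bromo-3-methoxyphenol; 6 (S)-but-3-en-2-ol
Product: 7 (R)-2-bromo-1-(but-3-en-2-yloxy)-3-methoxybenzene
Conditions: PPh3, DIAD, THF, 0 °C to rt
Reagents that add atoms: none
Why: Mitsunobu etherification proceeds by SN2 displacement with inversion, so the bought (S)-carbinol becomes the (R)-aryl ether; the bromine blocks the ortho position that will later carry the prenyl group.

Step 4
Reactants: 4 3-allyl-2,6-dihydroxy-4-methoxybenzaldehyde (2 equiv); 7 (R)-2-bromo-1-(but-3-en-2-yloxy)-3-methoxybenzene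
Product: 8 3-[(2E,4R)-4-(2-bromo-3-methoxyphenoxy)pent-2-en-1-yl]-2,6-dihydroxy-4-methoxybenzaldehyde
Conditions: second-generation Grubbs catalyst RuCl2(=CHPh)(PCy3)(H2IMes) (5 mol%), 1,4-benzoquinone (10 mol%), CH2Cl2, 40 °C; minor Z isomer removed by chromatography
Reagents that add atoms: none
Why: Olefin cross-metathesis between a rapidly dimerising allylarene (type 1 olefin) and a hindered secondary allylic ether (type 2 olefin) is cross-selective and E-selective; the stereocenter is not touched and benzoquinone suppresses double-bond migration.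

Step 5
Reactants: 8 3-[(2E,4R)-4-(2-bromo-3-methoxyphenoxy)pent-2-en-1-yl]-2,6-dihydroxy-4-methoxybenzaldehyde
Product: 10 3-[(2S,3E)-2-(3-bromo-2-hydroxy-4-methoxyphenyl)pent-3-en-1-yl]-2,6-dihydroxy-4-methoxybenzaldehyde, via ortho-dienone 9 (not isolated)
Conditions: PhNEt2, 175 °C, sealed tube under argon, stopped at full conversion
Reagents that add atoms: none
Why: Aromatic Claisen rearrangement through a chair transition state with the methyl group pseudo-equatorial forms the aryl–C bond on the face from which the C–O bond leaves, so the (R)-C–O stereocenter is transferred suprafacially into the (S)-benzylic stereocenter (the future C3) and an E-propenyl group; bromine leaves only one ortho carbon open.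

Step 6
Reactants: 10 3-[(2S,3E)-2-(3-bromo-2-hydroxy-4-methoxyphenyl)pent-3-en-1-yl]-2,6-dihydroxy-4-methoxybenzaldehyde
Product: 12 3-[(2R)-2-(3-bromo-2-hydroxy-4-methoxyphenyl)-3-hydroxypropyl]-2,6-dihydroxy-4-methoxybenzaldehyde, via secondary ozonide 11 (not isolated)
Conditions: O3, CH2Cl2, −78 °C (Sudan Red 7B end point); then NaBH4, EtOH, −78 to 0 °C
Reagents that add atoms: ozone, [O-][O+]=O
Why: Ozonolysis with reductive borohydride work-up cuts the only C=C to the primary alcohol without exposing the epimerisable α-aryl aldehyde; the doubly hydrogen-bonded ring A aldehyde sits as an unreactive phenoxide under borohydride at or below 0 °C, and the stereocenter is untouched (the descriptor becomes R only because the priorities change).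

Step 7
Reactants: 12 3-[(2R)-2-(3-bromo-2-hydroxy-4-methoxyphenyl)-3-hydroxypropyl]-2,6-dihydroxy-4-methoxybenzaldehyde
Product: 13 2,6-dihydroxy-3-{(2R)-3-hydroxy-2-[2-hydroxy-4-methoxy-3-(3-methylbut-2-en-1-yl)phenyl]propyl}-4-methoxybenzaldehyde
Conditions: tributyl(3-methylbut-2-en-1-yl)stannane (1.5 equiv), Pd2(dba)3 (5 mol%), P(t-Bu)3 (12 mol%), CsF (2.2 equiv), dioxane, 90 °C
Reagents that add atoms: tributyl(3-methylbut-2-en-1-yl)stannane, CCCC[Sn](CCCC)(CCCC)CC=C(C)C
Why: Stille coupling; zerovalent palladium with the bulky electron-rich phosphine inserts into the hindered electron-rich C–Br bond, and reductive elimination from the allyl–palladium intermediate occurs at the unsubstituted terminus to give the linear prenyl arene, with free OH and CHO groups tolerated.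

Step 8
Reactants: 13 2,6-dihydroxy-3-{(2R)-3-hydroxy-2-[2-hydroxy-4-methoxy-3-(3-methylbut-2-en-1-yl)phenyl]propyl}-4-methoxybenzaldehyde
Product: 14 (3R)-7-hydroxy-3-[2-hydroxy-4-methoxy-3-(3-methylbut-2-en-1-yl)phenyl]-5-methoxy-3,4-dihydro-2H-chromene-8-carbaldehyde (target)
Conditions: PPh3, DIAD, THF (0.01 M), 0 °C to rt
Reagents that add atoms: none
Why: Intramolecular Mitsunobu etherification (6-exo-tet); the betaine deprotonates the most acidic phenol, the ring A hydroxyl ortho to the aldehyde and next to the side chain, which displaces the activated primary alcohol, while the hindered and far less acidic di-ortho-substituted ring B phenol stays protonated; the stereocenter is not involved.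

**Compound list**

1 | 2,6-dihydroxy-4-methoxybenzaldehyde | O=Cc1c(O)cc(OC)cc1O | starting material
2 | 2-(allyloxy)-6-hydroxy-4-methoxybenzaldehyde | O=Cc1c(O)cc(OC)cc1OCC=C | intermediate
3 | 5-allyl-2-hydroxy-4-methoxy-6-oxocyclohexa-1,3-diene-1-carbaldehyde (Claisen dienone, racemic at C5) | O=CC1=C(O)C=C(OC)C(CC=C)C1=O | intermediate
4 | 3-allyl-2,6-dihydroxy-4-methoxybenzaldehyde | O=Cc1c(O)cc(OC)c(CC=C)c1O | intermediate
5 | 2-bromo-3-methoxyphenol | COc1cccc(O)c1Br | starting material
6 | (S)-but-3-en-2-ol | C[C@H](O)C=C | starting material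
7 | (R)-2-bromo-1-(but-3-en-2-yloxy)-3-methoxybenzene | C[C@@H](Oc1cccc(OC)c1Br)C=C | intermediate
8 | 3-[(2E,4R)-4-(2-bromo-3-methoxyphenoxy)pent-2-en-1-yl]-2,6-dihydroxy-4-methoxybenzaldehyde | C[C@@H](Oc1cccc(OC)c1Br)/C=C/Cc1c(OC)cc(O)c(C=O)c1O | intermediate
9 | 2-bromo-6-[(3E)-1-(3-formyl-2,4-dihydroxy-6-methoxyphenyl)pent-3-en-2-yl]-3-methoxycyclohexa-2,4-dien-1-one (Claisen dienone; side-chain stereocenter as in 10, ring C6 unassigned) | C/C=C/[C@H](Cc1c(OC)cc(O)c(C=O)c1O)C1C=CC(OC)=C(Br)C1=O | intermediate
10 | 3-[(2S,3E)-2-(3-bromo-2-hydroxy-4-methoxyphenyl)pent-3-en-1-yl]-2,6-dihydroxy-4-methoxybenzaldehyde | C/C=C/[C@H](Cc1c(OC)cc(O)c(C=O)c1O)c1ccc(OC)c(Br)c1O | intermediate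
11 | 3-[(2R)-2-(3-bromo-2-hydroxy-4-methoxyphenyl)-2-(5-methyl-1,2,4-trioxolan-3-yl)ethyl]-2,6-dihydroxy-4-methoxybenzaldehyde (secondary ozonide, mixture at the trioxolane carbons) | CC1OOC(O1)[C@H](Cc1c(OC)cc(O)c(C=O)c1O)c1ccc(OC)c(Br)c1O | intermediate
12 | 3-[(2R)-2-(3-bromo-2-hydroxy-4-methoxyphenyl)-3-hydroxypropyl]-2,6-dihydroxy-4-methoxybenzaldehyde | OC[C@H](Cc1c(OC)cc(O)c(C=O)c1O)c1ccc(OC)c(Br)c1O | intermediate
13 | 2,6-dihydroxy-3-{(2R)-3-hydroxy-2-[2-hydroxy-4-methoxy-3-(3-methylbut-2-en-1-yl)phenyl]propyl}-4-methoxybenzaldehyde | OC[C@H](Cc1c(OC)cc(O)c(C=O)c1O)c1ccc(OC)c(CC=C(C)C)c1O | intermediate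
14 | (3R)-7-hydroxy-3-[2-hydroxy-4-methoxy-3-(3-methylbut-2-en-1-yl)phenyl]-5-methoxy-3,4-dihydro-2H-chromene-8-carbaldehyde | COc1ccc([C@@H]2COc3c(C=O)c(O)cc(OC)c3C2)c(O)c1CC=C(C)C | target

**Step count and risks**

Total steps: 8. Longest linear sequence: 7 steps (1 → 2 → 4 → 8 → 10 → 12 → 13 → 14); the other branch (5 + 6 → 7) is one step.

The three steps most likely to fail:

Step 5 (chirality-transfer Claisen). The liberated ring B phenol sits next to a branched allyl group, which invites the phenol-mediated abnormal Claisen isomerisation on prolonged heating; the free ring A phenols can add side reactions, and any Z-olefin product erodes the enantiomeric purity. Fallback, from 8 back to 10: switch to a masked-phenol sequence. Treat 8 with N,O-bis(trimethylsilyl)acetamide in PhNEt2 at room temperature to give the bis(trimethylsilyl) ether of 8 F1. Heat this at 175 °C with excess silylating agent so that the new phenol is capped as it forms, giving the tris(trimethylsilyl) ether of 10 F2. Cleave the silyl ethers with K2CO3 in MeOH to return to 10. No free phenol is then present at high temperature.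

Step 7 (Stille prenylation). The bromide is flanked by OH and OMe, so protodebromination or some branched (1,1-dimethylallyl) product is possible. Fallback, from 12 back to 13: couple 12 with allyltributylstannane (Pd(PPh3)4, DMF, 90 °C), which has no regiochemical ambiguity, to give 3-[(2R)-2-(3-allyl-2-hydroxy-4-methoxyphenyl)-3-hydroxypropyl]-2,6-dihydroxy-4-methoxybenzaldehyde F3. Then convert allyl into prenyl by cross-metathesis with excess 2-methylbut-2-ene (second-generation Grubbs catalyst, CH2Cl2, 40 °C) to reach 13.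

Step 8 (Mitsunobu ring closure). The ring B 2'-hydroxyl could close a five-membered dihydrobenzofuran instead of the chroman. Fallback, from 13 back to 14: separate activation from ring closure. Convert the primary alcohol of 13 with PPh3, I2 and imidazole (CH2Cl2, 0 °C) into 2,6-dihydroxy-3-{(2R)-2-[2-hydroxy-4-methoxy-3-(3-methylbut-2-en-1-yl)phenyl]-3-iodopropyl}-4-methoxybenzaldehyde F4. Then treat with one equivalent of KHCO3 in DMF at room temperature; only the acidic ring A phenol is deprotonated and it closes the six-membered ring to give 14.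

**Further compounds**

F1 | step 5 | 3-[(2E,4R)-4-(2-bromo-3-methoxyphenoxy)pent-2-en-1-yl]-4-methoxy-2,6-bis(trimethylsilyloxy)benzaldehyde | C[C@@H](Oc1cccc(OC)c1Br)/C=C/Cc1c(OC)cc(O[Si](C)(C)C)c(C=O)c1O[Si](C)(C)C
F2 | step 5 | 3-{(2S,3E)-2-[3-bromo-4-methoxy-2-(trimethylsilyloxy)phenyl]pent-3-en-1-yl}-4-methoxy-2,6-bis(trimethylsilyloxy)benzaldehyde | C/C=C/[C@H](Cc1c(OC)cc(O[Si](C)(C)C)c(C=O)c1O[Si](C)(C)C)c1ccc(OC)c(Br)c1O[Si](C)(C)C
F3 | step 7 | 3-[(2R)-2-(3-allyl-2-hydroxy-4-methoxyphenyl)-3-hydroxypropyl]-2,6-dihydroxy-4-methoxybenzaldehyde | OC[C@H](Cc1c(OC)cc(O)c(C=O)c1O)c1ccc(OC)c(CC=C)c1O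
F4 | step 8 | 2,6-dihydroxy-3-{(2R)-2-[2-hydroxy-4-methoxy-3-(3-methylbut-2-en-1-yl)phenyl]-3-iodopropyl}-4-methoxybenzaldehyde | IC[C@H](Cc1c(OC)cc(O)c(C=O)c1O)c1ccc(OC)c(CC=C(C)C)c1O
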